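The numbers of this flask were set for the occasion; the flask was simulated.

The forms of the catalyst always add up to its charge, so whatever passes into spent catalyst is paid from a fixed purse.

    partner + free catalyst → catalyst intermediate A (k1 = 450 M⁻¹ s⁻¹)
    catalyst intermediate A → catalyst intermediate B (k2 = 12 s⁻¹)
    starting material + catalyst intermediate B → catalyst intermediate C (k3 = 87 M⁻¹ s⁻¹)
    catalyst intermediate C ⇌ by-product + catalyst intermediate D (K4 = 9.0 M, k4 = 37 s⁻¹)
    catalyst intermediate D ⇌ catalyst intermediate E (K5 = 0.39, k5 = 13 s⁻¹)
    catalyst intermediate E → free catalyst + target (k6 = 14 s⁻¹)
    target → over-reaction product (k7 = 8.8 × 10⁻⁵ s⁻¹)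
    catalyst intermediate E → spent catalyst A (k8 = 0.017 s⁻¹)
    starting material + catalyst intermediate D → spent catalyst B (k9 = 0.32 M⁻¹ s⁻¹)

in all of them: partner 0.220 M; free catalyst 1.1 mM; time 4.0 min

| charge | starting material |
|---|---|
| south-east | 0.040 M |
| south | 0.12 M |
| north-west | 0.30 M |

* [target] at the end for south-east, south, north-west, in this order
* how the row runs (rises, then falls / falls all the way / falls, then rises / rises all the way / hardly changes)

- a species is counted by the starting material in it: one spent catalyst B counts as two
- "hardly changes" means that all values lie within two and a half points (for a concentration: within two and a half percent of the largest)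
- run time (south-east): 4.0 min

So count the price of a turn. Hold intermediate E steady: it leaves back to intermediate D at 33.3 s⁻¹ or on to target at 14 s⁻¹, so intermediate D delivers target at 3.85 s⁻¹ times its own amount. Starting material strikes intermediate D with 0.32 M⁻¹ s⁻¹, a loss per turn that shrinks as starting material goes. Summed over the south-east charge, it costs 0.0605 of the catalyst. Intermediate E's own death, 0.00121 per target, adds 0.0442.

The sum, 0.105 in south-east, is the kill number: the catalyst, counted in charges of it, that must die for the whole starting material charge to turn once. Solve both ends. Below one, the catalyst outlasts the charge and the two terms are the spent fractions. Above one, the reaction stops at the fraction turned where the losses reach the whole catalyst charge. I put the join at one.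

| flask | spent B term | spent A term | kill number | fraction turned |
|---|---|---|---|---|
| south-east | 0.0605 | 0.0442 | 0.105 | 1 |
| south | 0.545 | 0.132 | 0.677 | 1 |
| north-west | 3.40 | 0.331 | 3.74 | 0.151 |

Was one number enough? It counts catalyst, not minutes. In the south flask 0.323 of the catalyst should survive. If that survivor stands as intermediate B (the resting state late in the run), it gives the last of the starting material a pseudo-first-order half-life of 22.4 s, shorter than the 4.0 min. Over-reaction needs a small correction: its half-life in south-east is 130 min, longer than the run. I commit to 0.0392 M, 0.117 M and 0.0443 M.

The forecast gives 0.039 M, 0.115 M and 0.045 M, a row that rises, then falls, holding that “starting material intercepts intermediate D about once in 40 turnovers, which kills the catalyst within a minute or so and caps the target near 0.045 M”. Its south figure lies below mine and its north-west figure above mine.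

The simulation gives 0.0391 M, 0.116 M and 0.0446 M, and the row rises, then falls. At the end of the north-west flask, the catalyst stands as 95.0% spent catalyst B and 5.02% spent catalyst A, with 84.1% of the starting material left. On the kill number's scale, south-east sits at 0.105 and south at 0.677, and the row turns at 0.13 M, where the number reads 0.822, still below one.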